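**Plan**

- Retrosynthetic cuts, in order: the two O–benzyl bonds on the 2-hydroxybenzyl arms; C4–C4a (ring C, acylation); O1–C2 (aryl ether); the ester that blocks the future C4a; the two ArCH2–C6/C8 bonds; the 7-O–CH3 bond.
- Forward: ring A is finished first on a phloroglucinol carboxylate (7-OMe, both benzyl arms, then loss of the ester). The C2–C3–C4 chain is then hung on through O1, and ring C is closed last by acylation at C4a.
- Enabling feature: after decarboxylation ring A is a 4,6-dibenzyl-5-methoxyresorcinol with a symmetry plane through the methoxy-bearing carbon (future C7) and its only CH (future C4a). Either hydroxyl therefore gives the same mono-ether, and C4a, lying between O1 and the free 5-OH, is the one carbon where ring C can close.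
- Stereochemistry: the single stereocentre C2 (S) comes from ethyl (R)-3-hydroxy-3-phenylpropanoate by Mitsunobu inversion and is carried unchanged through saponification, ring closure and hydrogenolysis.

Key step: step 6

Remark: flavanone numbering is used (O1, C2, C3, C4, C4a, C5–C8, C8a; ring A = benzo ring, ring C = pyranone ring). Assumption: compounds 1, 3 and 8 are purchased, 8 as a single enantiomer.

**Route**

Step 1
Reactants: 1 methyl 2,4,6-trihydroxybenzoate
Product: 2 methyl 2,6-dihydroxy-4-methoxybenzoate
Conditions: Me2SO4 (1.0 equiv), K2CO3 (1.05 equiv), acetone, rt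
Reagents that add atoms: dimethyl sulfate, COS(=O)(=O)OC
Why: Williamson O-methylation should be selective because the 4-hydroxyl, para to the ester and not hydrogen-bonded, is the most acidic and most accessible of the three, so one equivalent of alkylating agent should leave the two chelated ortho hydroxyls free.

Step 2
Reactants: 2 methyl 2,6-dihydroxy-4-methoxybenzoate; 3 2-(benzyloxy)benzyl alcohol (2.3 equiv)
Product: 5 methyl 3,5-bis[2-(benzyloxy)benzyl]-2,6-dihydroxy-4-methoxybenzoate, via mono-benzylated benzoate 4 (not isolated)
Conditions: Sc(OTf)3 (10 mol %), MeNO2/CH2Cl2, 0 → 40 °C, slow addition of 3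
Reagents that add atoms: none
Why: In this Lewis-acid-catalysed Friedel–Crafts benzylation with a benzylic alcohol, Sc(OTf)3 ionises 3 to an ortho-alkoxy-stabilised benzyl cation that can only substitute C3 and C5 of 2, the two ring carbons left open by the ester and each activated by three oxygen substituents, with water as the only by-product.

Step 3
Reactants: 5 methyl 3,5-bis[2-(benzyloxy)benzyl]-2,6-dihydroxy-4-methoxybenzoate
Product: 7 4,6-bis[2-(benzyloxy)benzyl]-5-methoxybenzene-1,3-diol, via free benzoic acid 6 (not isolated)
Conditions: KOH (6 equiv), EtOH/H2O (degassed), reflux, Ar; then 2 M HCl to pH 2, 60 °C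
Reagents that add atoms: none
Why: Saponification of the methyl ester followed by protodecarboxylation, which 2,6-dihydroxybenzoic acids of the phloroglucinol type undergo readily by ipso protonation on warming in dilute acid, should remove the blocking group while the benzyl and methyl ethers are inert to both media.

Step 4
Reactants: 7 4,6-bis[2-(benzyloxy)benzyl]-5-methoxybenzene-1,3-diol (2 equiv, excess recovered); 8 ethyl (R)-3-hydroxy-3-phenylpropanoate
Product: 9 ethyl (S)-3-{2,4-bis[2-(benzyloxy)benzyl]-5-hydroxy-3-methoxyphenoxy}-3-phenylpropanoate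
Conditions: PPh3, DIAD, THF, 0 °C → rt
Reagents that add atoms: none
Why: In this Mitsunobu etherification the phenoxide of 7 displaces the oxyphosphonium derivative of the secondary benzylic alcohol by SN2 with inversion, so the (R)-carbinol becomes the (S)-aryl ether (the future C2), and since the two hydroxyls of 7 are equivalent only one mono-ether can form, the excess of 7 holding back the bis-ether.

Step 5
Reactants: 9 ethyl (S)-3-{2,4-bis[2-(benzyloxy)benzyl]-5-hydroxy-3-methoxyphenoxy}-3-phenylpropanoate
Product: 10 (S)-3-{2,4-bis[2-(benzyloxy)benzyl]-5-hydroxy-3-methoxyphenoxy}-3-phenylpropanoic acid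
Conditions: LiOH·H2O, THF/H2O, 0 °C → rt; then 1 M HCl, 0 °C
Reagents that add atoms: lithium hydroxide, [Li+].[OH-]
Why: This mild ester saponification should be clean because the ionised phenol makes the aryloxide a poor leaving group, which disfavours E1cB loss to cinnamate, while the stereocentre carries no acidic hydrogen and is not touched.

Step 6
Reactants: 10 (S)-3-{2,4-bis[2-(benzyloxy)benzyl]-5-hydroxy-3-methoxyphenoxy}-3-phenylpropanoic acid
Product: 12 (S)-6,8-bis[2-(benzyloxy)benzyl]-5-hydroxy-7-methoxyflavanone, via acyl chloride 11 (not isolated)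
Conditions: (COCl)2 (1.1 equiv), DMF (cat.), CH2Cl2, 0 °C; then SnCl4 (2.2 equiv), CH2Cl2 (dilute), −78 → −30 °C; cold aq. HCl quench
Reagents that add atoms: none
Why: Oxalyl chloride with catalytic DMF converts the acid into acyl chloride 11, and SnCl4 then ionises it to an acylium ion (or its tight complex) that attacks C4a of ring A; loss of a proton from the arenium ion restores aromaticity and leaves the new C4–C4a bond. The closest known reaction type is the intramolecular Friedel–Crafts acylation of 3-aryloxypropanoic acids to chroman-4-ones. Ring C closes as a six-membered ring by electrophilic aromatic substitution, a 6-exo attack of the arene on the acyl carbon with annulation across the C4a–C8a edge of ring A. No stereocentre is formed; C2, set in step 4, is only a spectator. Regioselectivity needs no control element beyond the substitution pattern, since C4a is the only unsubstituted carbon of ring A and lies between the ether oxygen O1 and the small, strongly activating free 5-hydroxyl (bound as a tin phenoxide), which ends up hydrogen-bonded to the new ketone. The selectivities to be secured are C- over O-acylation of that phenol (the intramolecular ester would be an eight-membered lactone) and retention at C2, and both are served by the absence of base, dilution and temperatures of −78 to −30 °C, at which the benzyl ethers should survive SnCl4 and the benzylic C2–O1 bond should neither ionise nor open to the chalcone.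

Step 7
Reactants: 12 (S)-6,8-bis[2-(benzyloxy)benzyl]-5-hydroxy-7-methoxyflavanone
Product: 15 7-methoxydichamanetin, (S)-5-hydroxy-6,8-bis(2-hydroxybenzyl)-7-methoxyflavanone, via C6-arm phenol 13 (not isolated), via C8-arm phenol 14 (not isolated)
Conditions: H2 (1 atm), 10% Pd/C, EtOAc/MeOH, rt
Reagents that add atoms: none
Why: Heterogeneous hydrogenolysis of the two aryl benzyl ethers, which run through the two mono-benzyl ethers in parallel, is a standard last step for flavanones, whose ketone, diarylmethane units and cyclic benzylic C2–O1 bond are expected to persist under one atmosphere of hydrogen in neutral solvent, leaving C2 unchanged.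

**Compound list**

1 | methyl 2,4,6-trihydroxybenzoate | COC(=O)c1c(O)cc(O)cc1O | starting material
2 | methyl 2,6-dihydroxy-4-methoxybenzoate | COC(=O)c1c(O)cc(OC)cc1O | intermediate
3 | 2-(benzyloxy)benzyl alcohol | OCc1ccccc1OCc1ccccc1 | starting material
4 | methyl 3-[2-(benzyloxy)benzyl]-2,6-dihydroxy-4-methoxybenzoate | COC(=O)c1c(O)c(Cc2ccccc2OCc2ccccc2)c(OC)cc1O | intermediate (not isolated)
5 | methyl 3,5-bis[2-(benzyloxy)benzyl]-2,6-dihydroxy-4-methoxybenzoate | COC(=O)c1c(O)c(Cc2ccccc2OCc2ccccc2)c(OC)c(Cc2ccccc2OCc2ccccc2)c1O | intermediate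
6 | 3,5-bis[2-(benzyloxy)benzyl]-2,6-dihydroxy-4-methoxybenzoic acid | OC(=O)c1c(O)c(Cc2ccccc2OCc2ccccc2)c(OC)c(Cc2ccccc2OCc2ccccc2)c1O | intermediate (not isolated)
7 | 4,6-bis[2-(benzyloxy)benzyl]-5-methoxybenzene-1,3-diol | COc1c(Cc2ccccc2OCc2ccccc2)c(O)cc(O)c1Cc1ccccc1OCc1ccccc1 | intermediate
8 | ethyl (R)-3-hydroxy-3-phenylpropanoate | CCOC(=O)C[C@@H](O)c1ccccc1 | starting material
9 | ethyl (S)-3-{2,4-bis[2-(benzyloxy)benzyl]-5-hydroxy-3-methoxyphenoxy}-3-phenylpropanoate | CCOC(=O)C[C@@H](c1ccccc1)Oc1cc(O)c(Cc2ccccc2OCc2ccccc2)c(OC)c1Cc1ccccc1OCc1ccccc1 | intermediate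
10 | (S)-3-{2,4-bis[2-(benzyloxy)benzyl]-5-hydroxy-3-methoxyphenoxy}-3-phenylpropanoic acid | OC(=O)C[C@@H](c1ccccc1)Oc1cc(O)c(Cc2ccccc2OCc2ccccc2)c(OC)c1Cc1ccccc1OCc1ccccc1 | intermediate (key-step precursor)
11 | (S)-3-{2,4-bis[2-(benzyloxy)benzyl]-5-hydroxy-3-methoxyphenoxy}-3-phenylpropanoyl chloride | ClC(=O)C[C@@H](c1ccccc1)Oc1cc(O)c(Cc2ccccc2OCc2ccccc2)c(OC)c1Cc1ccccc1OCc1ccccc1 | intermediate (not isolated)
12 | (S)-6,8-bis[2-(benzyloxy)benzyl]-5-hydroxy-7-methoxyflavanone | COc1c(Cc2ccccc2OCc2ccccc2)c(O)c2c(c1Cc1ccccc1OCc1ccccc1)O[C@H](c1ccccc1)CC2=O | intermediate (key-step product)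
13 | (S)-8-[2-(benzyloxy)benzyl]-5-hydroxy-6-(2-hydroxybenzyl)-7-methoxyflavanone | COc1c(Cc2ccccc2O)c(O)c2c(c1Cc1ccccc1OCc1ccccc1)O[C@H](c1ccccc1)CC2=O | intermediate (not isolated)
14 | (S)-6-[2-(benzyloxy)benzyl]-5-hydroxy-8-(2-hydroxybenzyl)-7-methoxyflavanone | COc1c(Cc2ccccc2OCc2ccccc2)c(O)c2c(c1Cc1ccccc1O)O[C@H](c1ccccc1)CC2=O | intermediate (not isolated)
15 | 7-methoxydichamanetin, (2S)-5-hydroxy-6,8-bis(2-hydroxybenzyl)-7-methoxy-2-phenyl-2,3-dihydro-4H-chromen-4-one | COc1c(Cc2ccccc2O)c(O)c2c(c1Cc1ccccc1O)O[C@H](c1ccccc1)CC2=O | target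

**Step count**

Total: 7 steps. Longest linear sequence: 7 steps (1 → 15); compounds 3 and 8 enter as purchased materials.

**Steps most likely to fail, and fallbacks**

Step 2. The benzyl cation may condense with the alkoxyarene ring of another molecule of 3 instead of with 2, the second benzylation may stall, or the Lewis acid may strip benzyl ethers. The fallback changes the polarity of the C-benzylation and the order of events; it sets out from 1 and 3 and comes back at 5. Alcohol 3 would be converted with PBr3 (Et2O, 0 °C) into 2-(benzyloxy)benzyl bromide F1. The phloroglucinolate of 1 (aqueous KOH or NaOMe/MeOH, 0 °C) would then be C-alkylated twice with F1, the classical base-mediated C-benzylation of phloroglucinol carboxylates and acylphloroglucinols, to give methyl 3,5-bis[2-(benzyloxy)benzyl]-2,4,6-trihydroxybenzoate F2. Selective methylation of its non-chelated 4-hydroxyl (Me2SO4, K2CO3, acetone) would deliver 5.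

Step 4. The activated β-hydroxy ester may eliminate to ethyl cinnamate, the benzylic centre may partly ionise and erode the inversion, and both hydroxyls of 7 may be etherified. The fallback replaces the Mitsunobu reaction by ring opening of a β-lactone; it sets out from 8 (with 7 as the nucleophile) and comes back at 10, bypassing 9 and step 5. Ester 8 would be saponified (LiOH, THF/H2O) to (R)-3-hydroxy-3-phenylpropanoic acid F3 and cyclised by carboxyl activation (PhSO2Cl, pyridine, 0 °C, carbinol centre untouched) to (R)-4-phenyloxetan-2-one F4. The monosodium phenoxide of 7 (NaH, 1 equiv, DMF) should open F4 at the benzylic carbon by alkyl–oxygen cleavage with inversion, and acidification should give acid 10 directly.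

Step 6. The free phenol may be O-acylated or the material may oligomerise while the acyl chloride is being made, and the Lewis acid may ionise the C2–O1 bond (loss of configurational purity) or cleave benzyl ethers. The fallback keeps the C4–C4a disconnection but changes the oxidation level of the acylating carbon to a nitrile, for which a free phenol is the ideal partner; it sets out from 7 and comes back at 12. Mitsunobu coupling of 7 with purchased (R)-3-hydroxy-3-phenylpropanenitrile (N#CC[C@@H](O)c1ccccc1; PPh3, DIAD, THF) would give (S)-3-{2,4-bis[2-(benzyloxy)benzyl]-5-hydroxy-3-methoxyphenoxy}-3-phenylpropanenitrile F5. An intramolecular Houben–Hoesch reaction (ZnCl2, HCl gas, Et2O, 0 °C) should close ring C at C4a to the 4-imine of 12, (S)-6,8-bis[2-(benzyloxy)benzyl]-5-hydroxy-7-methoxyflavanone 4-imine F6, formed as its hydrochloride. Hydrolysis in warm water should then give 12.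

**Further compounds**

F1 | step 2 | 2-(benzyloxy)benzyl bromide | BrCc1ccccc1OCc1ccccc1
F2 | step 2 | methyl 3,5-bis[2-(benzyloxy)benzyl]-2,4,6-trihydroxybenzoate | COC(=O)c1c(O)c(Cc2ccccc2OCc2ccccc2)c(O)c(Cc2ccccc2OCc2ccccc2)c1O
F3 | step 4 | (R)-3-hydroxy-3-phenylpropanoic acid | OC(=O)C[C@@H](O)c1ccccc1
F4 | step 4 | (R)-4-phenyloxetan-2-one | O=C1C[C@@H](O1)c1ccccc1
F5 | step 6 | (S)-3-{2,4-bis[2-(benzyloxy)benzyl]-5-hydroxy-3-methoxyphenoxy}-3-phenylpropanenitrile | N#CC[C@@H](c1ccccc1)Oc1cc(O)c(Cc2ccccc2OCc2ccccc2)c(OC)c1Cc1ccccc1OCc1ccccc1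
F6 | step 6 | (S)-6,8-bis[2-(benzyloxy)benzyl]-5-hydroxy-7-methoxyflavanone 4-imine | COc1c(Cc2ccccc2OCc2ccccc2)c(O)c2c(c1Cc1ccccc1OCc1ccccc1)O[C@H](c1ccccc1)CC2=N
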